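**Retrosynthetic overview** (ring carbons C1–C6 as in the cyclohexenone name; side-chain carbons 1'–12' counted from the ring)

1. Last bond C3'–C4': Negishi sp2–sp3 coupling of an enantiopure 5-(3-iodobut-2-enyl)cyclohexenone with a homoallylic zinc reagent that already carries the trans-methyl lactone.
2. The cyclohexenone comes from a cyclobutenone by a hydride-triggered ring expansion by two carbons (4π ring opening, then 6π ring closure). The enabling feature: C1(=O), C2(OMe), C3(OMe) and C4(OH) are the four carbons and the oxygen pattern of dimethyl squarate with one carbonyl reduced, and C5–C6(CH3) is an (E)-1-methylalkenyl unit, so the ring is the protonated 6π-closure product of a 1,4-dioxidotriene. The ring is formed racemic and is resolved directly afterwards.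
3. The cyclobutenone comes from dimethyl squarate and the mono-lithiated, symmetric (2E,5E)-2,6-diiodohepta-2,5-diene (from hepta-2,5-diyne); the second vinyl iodide is the handle for the last coupling.
4. The zinc reagent comes from an (E)-iodoalkene (from pent-3-yn-1-ol) and the triflate of (3R,5S)-5-(hydroxymethyl)-3-methyloxolan-2-one, made from (5S)-5-(hydroxymethyl)oxolan-2-one (chiral pool, L-glutamic acid series) by trityl-directed trans methylation.
5. Ring order: the lactone ring is present from the start; the four-membered ring is commercial; the six-membered ring is made from it in step 4.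

Key step: step 4

**Remarks (assumptions)**

- The squarate adduct and the ring-expansion intermediates and product are racemic up to the resolution; where they have more than one stereocentre the SMILES shows the enantiomer that leads to the target.
- In step 5 the isothiourea catalyst is used as the antipode that acylates the (4S,5S,6S) alcohol faster.
- Cyclopentadienyl rings on zirconium are drawn σ-bonded in SMILES.

**Route**

Step 1
Reactants: 1 1-bromobut-2-yne; 2 prop-1-ynylmagnesium bromide
Product: 3 hepta-2,5-diyne
Conditions: CuCl (5 mol%), THF, 0 °C to rt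
Reagents that add atoms: none
Why: Copper-catalysed SN2 coupling of a propargylic bromide with an alkynylmagnesium bromide is the standard entry to skipped diynes and forms no stereocentre.

Step 2
Reactants: 3 hepta-2,5-diyne
Product: 5 (2E,5E)-2,6-diiodohepta-2,5-diene, via bis(alkenylzirconocene chloride) 4 (not isolated)
Conditions: Cp2Zr(H)Cl (2.6 equiv), THF, rt then 40 °C, dark; then I2 (2.6 equiv), THF, 0 °C
Reagents that add atoms: iodine, II
Why: Syn hydrozirconation of each methyl-substituted alkyne should place zirconium on the less hindered methyl-bearing carbon after equilibration with excess Cp2Zr(H)Cl, and iodinolysis with retention should give both (E)-2-iodoalkene ends (hydrozirconation–iodination).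

Step 3
Reactants: 5 (2E,5E)-2,6-diiodohepta-2,5-diene; 6 dimethyl squarate
Product: 8 rac-4-hydroxy-4-[(2E,5E)-6-iodohepta-2,5-dien-2-yl]-2,3-dimethoxycyclobut-2-en-1-one, via alkenyllithium 7 (not isolated)
Conditions: 5 (3 equiv), t-BuLi (2 equiv), Et2O, −78 °C; then 6 (1 equiv) in THF, −78 °C; aq. NH4Cl, −78 °C; excess 5 recovered
Reagents that add atoms: none
Why: Iodine–lithium exchange on one of the two equivalent vinyl iodides (diiodide in excess to suppress double exchange) should proceed with retention of alkene geometry, and the alkenyllithium should add 1,2 to one of the two equivalent carbonyl groups of dimethyl squarate (classical squarate mono-addition, the remaining carbonyl being a less electrophilic vinylogous ester), forming the carbinol centre as a racemate.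

Step 4
Reactants: 8 rac-4-hydroxy-4-[(2E,5E)-6-iodohepta-2,5-dien-2-yl]-2,3-dimethoxycyclobut-2-en-1-one
Product: 13 rac-(4R,5R,6R)-4-hydroxy-5-[(2E)-3-iodobut-2-en-1-yl]-2,3-dimethoxy-6-methylcyclohex-2-en-1-one, via trans-cyclobutenediolate 9 (not isolated), via trienediolate 10 (not isolated), via cyclohexadienolate 11 (not isolated), via C6-epimeric ketone 12 (not isolated)
Conditions: LiAlH4 (0.6 equiv), THF, −78 °C, then −78 to 0 °C; AcOH in THF, −78 °C; then DBU (0.2 equiv), CH2Cl2, rt
Reagents that add atoms: none
Why: LiAlH4 should first turn the tertiary OH into an alkoxyaluminate and then deliver hydride 1,2 to the neighbouring vinylogous-ester carbonyl from the oxygen-bearing face, which is also the face away from the branched alkenyl group, so that the two oxido groups of 9 are trans; on warming, the σ bond between the two sp3 ring carbons should open by conrotatory 4π electrocyclic ring opening with both oxido groups rotating outward and the alkenyl group and H inward (oxy-anion acceleration and torquoselectivity), giving only the triene 10 that has the geometry of an E,Z,E-hexatriene. Thermal disrotatory 6π electrocyclisation of 10, the only ring closure of the step, should form the C4–C5 bond and give dienolate 11, in which the outside substituents of the two termini, O at C4 and the CH2 chain at C5, must be cis. The closest known reaction type is the ring expansion of cyclobutenones to cyclohexenones by alkenyllithium addition, oxy-anion-accelerated ring opening and 6π closure, together with the conrotatory opening of squarate-derived trans-cyclobutene-1,2-diolates. C6 is set last: protonation of the enolate gives some of epimer 12, and DBU should equilibrate it to the 5,6-trans ketone, in which the C6 methyl avoids a 1,3-diaxial contact with the pseudoaxial C4 hydroxyl. The selectivity needed is hydride delivery syn to the alkoxide (secured by alkoxide direction and by the bulk of the 1-methylalkenyl group) and 1,2- rather than 1,4-reduction (the β-carbon is fully substituted and carries OMe). Because triene 10 is achiral the ring is formed as a racemate, which is resolved in step 5.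

Step 5
Reactants: 13 rac-(4R,5R,6R)-4-hydroxy-5-[(2E)-3-iodobut-2-en-1-yl]-2,3-dimethoxy-6-methylcyclohex-2-en-1-one
Product: 14 (4R,5R,6R)-4-hydroxy-5-[(2E)-3-iodobut-2-en-1-yl]-2,3-dimethoxy-6-methylcyclohex-2-en-1-one
Conditions: HyperBTM (2 mol%) of the required handedness, isobutyric anhydride (0.6 equiv), i-Pr2NEt (0.6 equiv), CHCl3, 0 °C, stopped a little beyond half conversion; chromatography
Reagents that add atoms: none
Why: Acylative kinetic resolution of a cyclic secondary allylic alcohol by a chiral isothiourea acyl-transfer catalyst, whose N-acyl isothiouronium ion recognises the C2=C3 π system next to the carbinol, should leave the slow-reacting (4R,5R,6R) alcohol in high enantiomeric purity once conversion passes one half, the ester of the antipode being removed by chromatography.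

Step 6
Reactants: 15 pent-3-yn-1-ol
Product: 16 tert-butyl(dimethyl)(pent-3-yn-1-yloxy)silane
Conditions: TBSCl, imidazole, CH2Cl2, rt
Reagents that add atoms: tert-butyldimethylsilyl chloride, CC(C)(C)[Si](C)(C)Cl
Why: Standard silylation of a primary alcohol.

Step 7
Reactants: 16 tert-butyl(dimethyl)(pent-3-yn-1-yloxy)silane
Product: 18 tert-butyl{[(3E)-4-iodopent-3-en-1-yl]oxy}dimethylsilane, via alkenylzirconocene chloride 17 (not isolated)
Conditions: Cp2Zr(H)Cl (1.5 equiv), THF, rt then 40 °C; then I2, 0 °C
Reagents that add atoms: iodine, II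
Why: Hydrozirconation–iodination as in step 2, with syn addition, zirconium on the methyl-bearing alkyne carbon and iodinolysis with retention, should give the (E)-iodoalkene.

Step 8
Reactants: 19 (5S)-5-(hydroxymethyl)oxolan-2-one
Product: 20 (5S)-5-[(trityloxy)methyl]oxolan-2-one
Conditions: TrCl, pyridine, DMAP (cat.), CH2Cl2, rt
Reagents that add atoms: trityl chloride, ClC(c1ccccc1)(c1ccccc1)c1ccccc1
Why: Tritylation of the primary alcohol installs the bulky group that shields one face of the lactone enolate in the next step.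

Step 9
Reactants: 20 (5S)-5-[(trityloxy)methyl]oxolan-2-one
Product: 22 (3R,5S)-3-methyl-5-[(trityloxy)methyl]oxolan-2-one, via lithium enolate 21 (not isolated)
Conditions: LiN(i-Pr)2, THF, −78 °C; then MeI, −78 to −40 °C
Reagents that add atoms: iodomethane, CI
Why: Alkylation of the lithium enolate of a γ-substituted γ-butyrolactone should occur anti to the trityloxymethyl group at C5, which sets the (3R) methyl centre trans to the C5 substituent.

Step 10
Reactants: 22 (3R,5S)-3-methyl-5-[(trityloxy)methyl]oxolan-2-one
Product: 23 (3R,5S)-5-(hydroxymethyl)-3-methyloxolan-2-one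
Conditions: AcOH/H2O (4:1), 50 °C
Reagents that add atoms: none
Why: Acid solvolysis of the trityl ether through the stabilised trityl cation leaves the lactone and both stereocentres untouched.

Step 11
Reactants: 23 (3R,5S)-5-(hydroxymethyl)-3-methyloxolan-2-one
Product: 24 [(2S,4R)-4-methyl-5-oxooxolan-2-yl]methyl trifluoromethanesulfonate
Conditions: Tf2O, pyridine, CH2Cl2, −40 °C; used crude
Reagents that add atoms: trifluoromethanesulfonic anhydride, O=S(=O)(OS(=O)(=O)C(F)(F)F)C(F)(F)F
Why: Triflation of the primary alcohol under buffered conditions gives a reactive electrophile without touching a stereocentre.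

Step 12
Reactants: 18 tert-butyl{[(3E)-4-iodopent-3-en-1-yl]oxy}dimethylsilane; 24 [(2S,4R)-4-methyl-5-oxooxolan-2-yl]methyl trifluoromethanesulfonate
Product: 27 (3R,5S)-5-[(2E)-5-{[tert-butyl(dimethyl)silyl]oxy}-2-methylpent-2-en-1-yl]-3-methyloxolan-2-one, via alkenyllithium 25 (not isolated), via alkenylmagnesium bromide 26 (not isolated)
Conditions: 18 (1.3 equiv), t-BuLi (2.6 equiv), Et2O, −78 °C; MgBr2·OEt2, −78 to −40 °C; CuBr·SMe2 (10 mol%), then 24 in THF, −78 to −30 °C
Reagents that add atoms: none
Why: Iodine–lithium exchange with retention, transmetalation to magnesium and copper-catalysed SN2 displacement of the primary triflate by the alkenyl group should be faster at low temperature than addition to the lactone carbonyl, and should keep the alkene geometry and both lactone stereocentres.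

Step 13
Reactants: 27 (3R,5S)-5-[(2E)-5-{[tert-butyl(dimethyl)silyl]oxy}-2-methylpent-2-en-1-yl]-3-methyloxolan-2-one
Product: 28 (3R,5S)-5-[(2E)-5-hydroxy-2-methylpent-2-en-1-yl]-3-methyloxolan-2-one
Conditions: HF·pyridine, THF, 0 °C to rt
Reagents that add atoms: none
Why: Fluoride cleavage of the primary silyl ether under mildly acidic conditions leaves the lactone intact.

Step 14
Reactants: 28 (3R,5S)-5-[(2E)-5-hydroxy-2-methylpent-2-en-1-yl]-3-methyloxolan-2-one
Product: 29 (3R,5S)-5-[(2E)-5-iodo-2-methylpent-2-en-1-yl]-3-methyloxolan-2-one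
Conditions: I2, PPh3, imidazole, CH2Cl2, 0 °C
Reagents that add atoms: iodine, II
Why: Appel-type iodination of the primary alcohol proceeds by SN2 displacement of the alkoxyphosphonium ion.

Step 15
Reactants: 29 (3R,5S)-5-[(2E)-5-iodo-2-methylpent-2-en-1-yl]-3-methyloxolan-2-one; 14 (4R,5R,6R)-4-hydroxy-5-[(2E)-3-iodobut-2-en-1-yl]-2,3-dimethoxy-6-methylcyclohex-2-en-1-one
Product: 31 (4R,5R,6R)-4-hydroxy-2,3-dimethoxy-6-methyl-5-{(2E,6E)-3,7-dimethyl-8-[(2S,4R)-4-methyl-5-oxooxolan-2-yl]octa-2,6-dien-1-yl}cyclohex-2-en-1-one, via alkylzinc iodide 30 (not isolated)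
Conditions: 29 (2.5 equiv), Zn powder, LiCl, THF, 40 °C; then 14, PdCl2(dppf) (5 mol%; dppf = 1,1'-bis(diphenylphosphino)ferrocene), THF/NMP, rt to 40 °C
Reagents that add atoms: none
Why: Zinc insertion into the primary iodide should give a homoallylic zinc iodide that tolerates the lactone, and Negishi coupling with the alkenyl iodide (oxidative addition to zerovalent palladium, transmetalation, reductive elimination) should form the C3'–C4' bond with retention of the (E) geometry, the alkylzinc reagent being compatible with the free hydroxyl group and the enone.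

**Compound list**

1 | 1-bromobut-2-yne | CC#CCBr | starting material
2 | prop-1-ynylmagnesium bromide | CC#C[Mg]Br | starting material
3 | hepta-2,5-diyne | CC#CCC#CC | intermediate
4 | (2E,5E)-hepta-2,5-diene-2,6-diylbis[chlorobis(cyclopentadienyl)zirconium] (not isolated) | C/C(=C\C/C=C(\C)[Zr](Cl)(C1C=CC=C1)C1C=CC=C1)[Zr](Cl)(C1C=CC=C1)C1C=CC=C1 | intermediate
5 | (2E,5E)-2,6-diiodohepta-2,5-diene | C/C(I)=C\C/C=C(\C)I | intermediate
6 | dimethyl squarate (3,4-dimethoxycyclobut-3-ene-1,2-dione) | COC1=C(OC)C(=O)C1=O | starting material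
7 | [(2Z,5E)-6-iodohepta-2,5-dien-2-yl]lithium (one iodine of 5 replaced by Li with retention; the descriptor changes only because Li ranks below CH3; not isolated) | C/C([Li])=C\C/C=C(\C)I | intermediate
8 | rac-4-hydroxy-4-[(2E,5E)-6-iodohepta-2,5-dien-2-yl]-2,3-dimethoxycyclobut-2-en-1-one | COC1=C(OC)C(O)(/C(C)=C/C/C=C(\C)I)C1=O | intermediate
9 | rac-trans-1-[(2E,5E)-6-iodohepta-2,5-dien-2-yl]-3,4-dimethoxycyclobut-3-ene-1,2-diolate (lithium alkoxyaluminate, drawn as the dianion; not isolated) | COC1=C(OC)[C@@]([O-])(/C(C)=C/C/C=C(\C)I)[C@H]1[O-] | intermediate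
10 | ring-opened 9-iodo-2,3-dimethoxy-5-methyldeca-1,3,5,8-tetraene-1,4-diolate, both oxido groups outside and the alkenyl group inside (dianion drawn; not isolated) | [O-]/C=C(OC)/C(OC)=C([O-])\C(C)=C\C/C=C(\C)I | intermediate
11 | rac-cis-6-[(2E)-3-iodobut-2-en-1-yl]-3,4-dimethoxy-1-methyl-5-oxidocyclohexa-1,3-dien-2-olate (dianion drawn; not isolated) | COC1=C(OC)[C@H]([O-])[C@H](C/C=C(\C)I)C(C)=C1[O-] | intermediate
12 | rac-(4R,5R,6S)-4-hydroxy-5-[(2E)-3-iodobut-2-en-1-yl]-2,3-dimethoxy-6-methylcyclohex-2-en-1-one (C6 epimer; not isolated) | COC1=C(OC)[C@H](O)[C@H](C/C=C(\C)I)[C@H](C)C1=O | intermediate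
13 | rac-(4R,5R,6R)-4-hydroxy-5-[(2E)-3-iodobut-2-en-1-yl]-2,3-dimethoxy-6-methylcyclohex-2-en-1-one (racemate) | COC1=C(OC)[C@H](O)[C@H](C/C=C(\C)I)[C@@H](C)C1=O | intermediate
14 | (4R,5R,6R)-4-hydroxy-5-[(2E)-3-iodobut-2-en-1-yl]-2,3-dimethoxy-6-methylcyclohex-2-en-1-one (single enantiomer) | COC1=C(OC)[C@H](O)[C@H](C/C=C(\C)I)[C@@H](C)C1=O | intermediate
15 | pent-3-yn-1-ol | CC#CCCO | starting material
16 | tert-butyl(dimethyl)(pent-3-yn-1-yloxy)silane | CC#CCCO[Si](C)(C)C(C)(C)C | intermediate
17 | chlorobis(cyclopentadienyl)[(2E)-5-{[tert-butyl(dimethyl)silyl]oxy}pent-2-en-2-yl]zirconium (not isolated) | C/C(=C\CCO[Si](C)(C)C(C)(C)C)[Zr](Cl)(C1C=CC=C1)C1C=CC=C1 | intermediate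
18 | tert-butyl{[(3E)-4-iodopent-3-en-1-yl]oxy}dimethylsilane | C/C(I)=C\CCO[Si](C)(C)C(C)(C)C | intermediate
19 | (5S)-5-(hydroxymethyl)oxolan-2-one | OC[C@@H]1CCC(=O)O1 | starting material
20 | (5S)-5-[(trityloxy)methyl]oxolan-2-one | c1ccccc1C(c1ccccc1)(c1ccccc1)OC[C@@H]1CCC(=O)O1 | intermediate
21 | lithium enolate of 20, lithium (5S)-5-[(trityloxy)methyl]-4,5-dihydrofuran-2-olate (not isolated) | c1ccccc1C(c1ccccc1)(c1ccccc1)OC[C@@H]1CC=C(O[Li])O1 | intermediate
22 | (3R,5S)-3-methyl-5-[(trityloxy)methyl]oxolan-2-one | c1ccccc1C(c1ccccc1)(c1ccccc1)OC[C@@H]1C[C@@H](C)C(=O)O1 | intermediate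
23 | (3R,5S)-5-(hydroxymethyl)-3-methyloxolan-2-one | OC[C@@H]1C[C@@H](C)C(=O)O1 | intermediate
24 | [(2S,4R)-4-methyl-5-oxooxolan-2-yl]methyl trifluoromethanesulfonate | O=S(=O)(OC[C@@H]1C[C@@H](C)C(=O)O1)C(F)(F)F | intermediate
25 | [(2Z)-5-{[tert-butyl(dimethyl)silyl]oxy}pent-2-en-2-yl]lithium (iodine of 18 replaced by Li with retention; not isolated) | C/C([Li])=C\CCO[Si](C)(C)C(C)(C)C | intermediate
26 | bromo[(2E)-5-{[tert-butyl(dimethyl)silyl]oxy}pent-2-en-2-yl]magnesium (not isolated) | C/C([Mg]Br)=C\CCO[Si](C)(C)C(C)(C)C | intermediate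
27 | (3R,5S)-5-[(2E)-5-{[tert-butyl(dimethyl)silyl]oxy}-2-methylpent-2-en-1-yl]-3-methyloxolan-2-one | CC(C)(C)[Si](C)(C)OCC/C=C(\C)C[C@@H]1C[C@@H](C)C(=O)O1 | intermediate
28 | (3R,5S)-5-[(2E)-5-hydroxy-2-methylpent-2-en-1-yl]-3-methyloxolan-2-one | OCC/C=C(\C)C[C@@H]1C[C@@H](C)C(=O)O1 | intermediate
29 | (3R,5S)-5-[(2E)-5-iodo-2-methylpent-2-en-1-yl]-3-methyloxolan-2-one | ICC/C=C(\C)C[C@@H]1C[C@@H](C)C(=O)O1 | intermediate
30 | iodo{(3E)-4-methyl-5-[(2S,4R)-4-methyl-5-oxooxolan-2-yl]pent-3-en-1-yl}zinc (not isolated) | I[Zn]CC/C=C(\C)C[C@@H]1C[C@@H](C)C(=O)O1 | intermediate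
31 | (4R,5R,6R)-4-hydroxy-2,3-dimethoxy-6-methyl-5-{(2E,6E)-3,7-dimethyl-8-[(2S,4R)-4-methyl-5-oxooxolan-2-yl]octa-2,6-dien-1-yl}cyclohex-2-en-1-one | COC1=C(OC)[C@H](O)[C@H](C/C=C(\C)CC/C=C(\C)C[C@@H]2C[C@@H](C)C(=O)O2)[C@@H](C)C1=O | target

**Summary**

Total step count: 15. Longest linear sequence: 8 steps (steps 8 to 15, from 19 to 31).

**Steps most likely to fail, with fallbacks**

Step 4. What may go wrong: hydride delivery to the wrong face of the carbonyl, giving the cis-diolate, which opens to a triene that cannot close or that closes to the C4 epimer; sluggish ring opening while the alkoxides are bound to aluminium; or protonation of the ring-opened dienolate before closure. The fallback sets out from 8 and returns at 13, and it runs the ring expansion thermally on a neutral, purified precursor. The tertiary hydroxyl of 8 is silylated (Et3SiOTf, 2,6-lutidine, CH2Cl2, −78 °C) to the O-triethylsilyl cyclobutenone F1. Luche reduction (NaBH4, CeCl3·7H2O, MeOH, −78 °C) should give the trans-2-silyloxycyclobutenol F2, which is freed from any cis isomer by cold chromatography. A second silylation (Et3SiOTf, 2,6-lutidine) gives the trans-bis(triethylsilyl) ether F3. Heating F3 in toluene (80 to 100 °C) should open it with both silyloxy groups outside to the bis(silyloxy)triene F4, which is not isolated and closes by 6π electrocyclisation to the bis(silyloxy)cyclohexadiene F5. HF·pyridine in THF cleaves both silicon–oxygen bonds and DBU equilibrates C6, which gives 13.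

Step 5. What may go wrong: insufficient discrimination between the enantiomers, because the carbinol is flanked on both sides, so that the recovered alcohol is not enantiopure at an acceptable conversion. The fallback sets out from 13 and returns at 14, and it replaces the catalytic resolution by a covalent one. Steglich esterification of 13 with (S)-2-methoxy-2-phenylacetic acid (DCC, DMAP, CH2Cl2, 0 °C) gives the diastereomeric esters, the (4R,5R,6R)-alcohol (S)-2-methoxy-2-phenylacetate F6 and the (4S,5S,6S)-alcohol (S)-2-methoxy-2-phenylacetate F7. These are separated by chromatography or crystallisation, and methanolysis of F6 (K2CO3, MeOH, 0 °C) gives 14.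

Step 15. What may go wrong: protonation of the alkylzinc reagent by the free hydroxyl group, or slow transmetalation, so that reduced side chain and unreacted alkenyl iodide are recovered. The fallback sets out from 29 and 14 and returns at 31, and it needs no preformed organometallic. The two iodides are joined directly by nickel-catalysed reductive cross-electrophile coupling (NiCl2(dme) (10 mol%), 4,4'-di-tert-butyl-2,2'-bipyridine, Mn powder, NaI (cat.), DMPU, rt), which tolerates hydroxyl, ketone and lactone groups. This fallback makes no new compound (F0).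

**Further compounds**

F1 | step 4 | rac-4-[(2E,5E)-6-iodohepta-2,5-dien-2-yl]-2,3-dimethoxy-4-[(triethylsilyl)oxy]cyclobut-2-en-1-one | COC1=C(OC)C(O[Si](CC)(CC)CC)(/C(C)=C/C/C=C(\C)I)C1=O
F2 | step 4 | rac-trans-2-[(2E,5E)-6-iodohepta-2,5-dien-2-yl]-3,4-dimethoxy-2-[(triethylsilyl)oxy]cyclobut-3-en-1-ol | COC1=C(OC)[C@@](O[Si](CC)(CC)CC)(/C(C)=C/C/C=C(\C)I)[C@H]1O
F3 | step 4 | rac-trans-3-[(2E,5E)-6-iodohepta-2,5-dien-2-yl]-1,2-dimethoxy-3,4-bis[(triethylsilyl)oxy]cyclobut-1-ene | COC1=C(OC)[C@@](O[Si](CC)(CC)CC)(/C(C)=C/C/C=C(\C)I)[C@H]1O[Si](CC)(CC)CC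
F4 | step 4 | 9-iodo-2,3-dimethoxy-5-methyl-1,4-bis[(triethylsilyl)oxy]deca-1,3,5,8-tetraene, both silyloxy groups outside (not isolated) | CC[Si](CC)(CC)O/C=C(OC)/C(OC)=C(O[Si](CC)(CC)CC)\C(C)=C\C/C=C(\C)I
F5 | step 4 | rac-cis-6-[(2E)-3-iodobut-2-en-1-yl]-3,4-dimethoxy-1-methyl-2,5-bis[(triethylsilyl)oxy]cyclohexa-1,3-diene | COC1=C(OC)[C@H](O[Si](CC)(CC)CC)[C@H](C/C=C(\C)I)C(C)=C1O[Si](CC)(CC)CC
F6 | step 5 | (S)-2-methoxy-2-phenylacetate of the (4R,5R,6R) alcohol 14 | COC1=C(OC)[C@H](OC(=O)[C@@H](OC)c2ccccc2)[C@H](C/C=C(\C)I)[C@@H](C)C1=O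
F7 | step 5 | (S)-2-methoxy-2-phenylacetate of the (4S,5S,6S) alcohol | COC1=C(OC)[C@@H](OC(=O)[C@@H](OC)c2ccccc2)[C@@H](C/C=C(\C)I)[C@H](C)C1=O
F0 | step 15 | none | none
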